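**The question.** Which form holds most X after 2.0 min in alpha and in zeta, and how much? Follow one E at a time.

in all of them: X 0.20 mM

| run | E | remark | time |
|---|---|---|---|
| Tuesday's | 1.6 equiv | run made earlier |  |
| Saturday's | 2.5 equiv | run made earlier |  |
| alpha | 2.10 equiv |  | 2.0 min |
| zeta | 1.10 equiv |  | 2.0 min |

| run | time / s | X / % | Z / % | Q / % | D / % |
|---|---|---|---|---|---|
| Tuesday's | 10.0 | 61.1 | 23.7 | 3.9 | 7.2 |
| Tuesday's | 30.0 | 34.9 | 25.1 | 5.5 | 27.6 |
| Tuesday's | 60.0 | 26.5 | 23.0 | 4.2 | 37.8 |
| Tuesday's | 80.0 | 25.1 | 21.4 | 5.0 | 41.2 |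
| Tuesday's | 120 | 23.5 | 20.7 | 5.7 | 41.5 |
| Saturday's | 10.0 | 46.1 | 26.1 | 5.6 | 17.2 |
| Saturday's | 30.0 | 19.6 | 19.7 | 3.8 | 49.2 |
| Saturday's | 60.0 | 11.3 | 12.8 | 3.1 | 64.5 |
| Saturday's | 80.0 | 10.4 | 11.2 | 2.4 | 69.3 |
| Saturday's | 120 | 8.3 | 9.3 | 2.4 | 73.5 |

(scatter of a reading: 0.5 percentage points)

- a species is counted by the X in it: one L counts as two
- amounts and yields of D count L too
- amounts and yields of J count G too
- given per volume of solution although it is solid: G
- the analysis behind the earlier runs scatters by 0.5 percentage points, standard deviation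
- on the list of suspects stand: X + E -> J + Z; Z + E -> J + Q; Q + E <-> J + D; X + D <-> L; G <-> J
- in an amount of D, one L counts as one D

- which of these there is most of at the end, counted by the X in it, alpha (D / X / Z / Q)
- which of these there is most of at the end, counted by the X in it, zeta (D / X / Z / Q)
- the largest of these amounts at the end, in percent of the X charged, alpha
- the largest of these amounts at the end, in percent of the X charged, zeta

**Ledger entries.** E is the limiting reagent here. Each E taken is one exchange, so a Z has cost one E, a Q 2 and a D 3, whether or not that D sits in L. Tuesday's last readings book 1.57 equiv of the 1.6 equiv charged, Saturday's 2.35 of 2.5 equiv. I book the mean of those two shares as spent.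

**The fork.** An E can land on X, on Z or on Q, and the landing on Q is the third E charged to each D; the E not taken by Q forks between X and Z. I assume a selectivity factor of 2, so its chance of landing on X is [X]/([X]+2[Z]). Followed through, this gives Z = u − u squared, with u the share of X that has taken no E, free or in L. At Tuesday's end u is 32.1%, and the rule gives Z 21.8% against 20.7% read. At Saturday's end u is 14.8%, and it gives 12.6% against 9.3%, so it runs high there.

**Closing the books.** Booking Q as D, the spend per X is 3 − 5u + 2u squared. Alpha spends 2.01 equiv, so 21.6% of its X is the untouched share, X that has taken no E. The readings' mean shortfall, 7.55%, is X held in L, and mean Q is 4.05%. So alpha has free X 14.1%, Z 16.9% and D 57.4%. Zeta spends 1.05 equiv, so u is 48.2%, with free X 40.7%, Z 25.0% and D 22.8%.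

**The forecast.** It says D at 60% for alpha, above my 57.4%, and X at 40% for zeta, beside my 40.7%, its ground being “Treating X and Z as competing for E”.

**The flask.** Alpha ends with D at 60.5%, zeta with X at 37.7%.

    X + E → J + Z (k = 170 /M/s)
    Z + E → J + Q (k = 290 /M/s)
    Q + E ⇌ J + D (K = 7.50, k = 1500 /M/s)
    X + D ⇌ L, settled at all times (K = 5100 /M)
    G ⇌ J, rate k5*(cs5 - [J]) while solid is left; crystals form when [J] > cs5 (solubility = 0.00320 mM, k = 4.40 /s)

**What turns it.** Alpha's untouched share stands at 21.2%, beside the 21.6% reckoned. The equivalents of E are the main reason for alpha's low X, 13.8% against 37.7% on zeta's charge, so weigh E with care. The flask like zeta but with 2.80 equiv of E ends with most X in D. The ledger there books 2.68 equiv, so u is 6.49%, leaving D with Q at 87.4%. That flask holds D and Q together at 83.5%.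

Readings and results are simulated with made-up constants; scatter was added.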